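**Plan**

Atoms are numbered as in eremophilanes: ring A = C1, C2, C3 (ester O), C4 (CH3), C5 (angular CH3), C10; ring B = C5, C6, C7 (isopropylidene), C8 (C=O), C9, C10.
Retrosynthesis cuts, in order: the C3–O ester bond (Mitsunobu, inversion); the C7=C11 isopropylidene bond (acetone aldol); C8–C9 and C5–C10 together; then C6–C7 (Suzuki), C5–CH3 (carboalumination) and C3–C4 (aldol).
Enabling feature: in ring B the C9=C10 double bond lies between the two bonds to be made and C5–C6–C7–C8 is a four-carbon path, the retron of an alkyne-plus-diene [4+2]. The ring A atoms C1–C4 tie alkyne carbon C10 to diene terminus C5, so one cycloaddition of an acyclic dienyne closes ring A and ring B and makes quaternary C5.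
Forward: linear dienyne from small commercial pieces, then a rhodium-catalysed [4+2] that closes rings A and B at once, then C8 ether to ketone, reductive aldol and dehydration for the isopropylidene, and the side-chain acid joined last.
Stereochemistry: C3 and C4 come from one auxiliary-controlled syn aldol. C5 is relayed from C4 and C3 in the cycloaddition; C3 is carried as its epimer so that both tether substituents sit pseudo-equatorial. C3 is inverted to the natural configuration in the final Mitsunobu esterification, and side-chain C6 is bought as (S)-2-methylbutan-1-ol.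

Key step: step 11

Assumption: the aldol adduct of step 13 is drawn as the C7 epimer expected from addition anti to the angular methyl; this centre is erased in step 14, so its configuration does not affect the route.

**Route**

Step 1
Reactants: 1 ethyl (2Z)-3-iodoprop-2-enoate; 2 ethynyltrimethylsilane
Product: 3 ethyl (2Z)-5-(trimethylsilyl)pent-2-en-4-ynoate
Conditions: PdCl2(PPh3)2 (2 mol%), CuI (4 mol%), Et3N, THF, 0 °C → rt
Reagents that add atoms: none
Why: Sonogashira coupling of a (Z)-β-iodoacrylate with a terminal alkyne proceeds with retention of alkene geometry, so the cis C1=C2 unit of ring A is fixed from a commercial iodide.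

Step 2
Reactants: 3 ethyl (2Z)-5-(trimethylsilyl)pent-2-en-4-ynoate
Product: 4 (2Z)-5-(trimethylsilyl)pent-2-en-4-yn-1-ol
Conditions: i-Bu2AlH (2.2 equiv), CH2Cl2, −78 °C; aq. potassium sodium tartrate work-up
Reagents that add atoms: none
Why: i-Bu2AlH reduces the conjugated ester to the allylic alcohol (1,2-hydride reduction) at low temperature without touching the silylalkyne or the (Z)-alkene.

Step 3
Reactants: 4 (2Z)-5-(trimethylsilyl)pent-2-en-4-yn-1-ol
Product: 5 (2Z)-5-(trimethylsilyl)pent-2-en-4-ynal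
Conditions: Dess–Martin periodinane, NaHCO3, CH2Cl2, 0 °C; used at once
Reagents that add atoms: none
Why: Dess–Martin oxidation under buffered, non-acidic conditions should give the (Z)-enal without isomerisation to the (E)-isomer.

Step 4
Reactants: 5 (2Z)-5-(trimethylsilyl)pent-2-en-4-ynal; 6 (4S)-4-benzyl-3-propanoyl-1,3-oxazolidin-2-one
Product: 8 (4S)-4-benzyl-3-[(2S,3R,4Z)-3-hydroxy-2-methyl-7-(trimethylsilyl)hept-4-en-6-ynoyl]-1,3-oxazolidin-2-one, via boron enolate 7 (not isolated)
Conditions: 6, n-Bu2BOTf, Et3N, CH2Cl2, −78 → 0 °C; then 5, −78 → 0 °C; pH 7 buffer (NaH2PO4/Na2HPO4), MeOH, H2O2 work-up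
Reagents that add atoms: di-n-butylboron triflate, CCCCB(CCCC)OS(=O)(=O)C(F)(F)F (boron and butyl groups are carried only by intermediate 7)
Why: Evans syn-aldol reaction: the (Z)-boron enolate 7 reacts through a Zimmerman–Traxler chair whose enolate face is fixed by the (S)-benzyl auxiliary, which sets C3 (R) and C4 together as the syn pair.

Step 5
Reactants: 8 (4S)-4-benzyl-3-[(2S,3R,4Z)-3-hydroxy-2-methyl-7-(trimethylsilyl)hept-4-en-6-ynoyl]-1,3-oxazolidin-2-one
Product: 9 (4S)-4-benzyl-3-[(2S,3R,4Z)-3-[(tert-butyldimethylsilyl)oxy]-2-methyl-7-(trimethylsilyl)hept-4-en-6-ynoyl]-1,3-oxazolidin-2-one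
Conditions: TBSOTf, 2,6-lutidine, CH2Cl2, −78 → 0 °C
Reagents that add atoms: tert-butyldimethylsilyl triflate, CC(C)(C)[Si](C)(C)OS(=O)(=O)C(F)(F)F
Why: Silyl ether formation with the triflate and a hindered base protects the secondary alcohol without disturbing the imide or the (Z)-enyne.

Step 6
Reactants: 9 (4S)-4-benzyl-3-[(2S,3R,4Z)-3-[(tert-butyldimethylsilyl)oxy]-2-methyl-7-(trimethylsilyl)hept-4-en-6-ynoyl]-1,3-oxazolidin-2-one
Product: 10 (2R,3R,4Z)-3-[(tert-butyldimethylsilyl)oxy]-2-methyl-7-(trimethylsilyl)hept-4-en-6-yn-1-ol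
Conditions: LiBH4, MeOH (1 equiv), THF, 0 °C
Reagents that add atoms: none
Why: LiBH4 reductively cleaves the N-acyl oxazolidinone to the primary alcohol (hydride reduction of the exocyclic imide carbonyl) without epimerising C4, and the auxiliary is recovered.

Step 7
Reactants: 10 (2R,3R,4Z)-3-[(tert-butyldimethylsilyl)oxy]-2-methyl-7-(trimethylsilyl)hept-4-en-6-yn-1-ol
Product: 11 (2S,3R,4Z)-3-[(tert-butyldimethylsilyl)oxy]-2-methyl-7-(trimethylsilyl)hept-4-en-6-ynal
Conditions: Dess–Martin periodinane, NaHCO3, CH2Cl2, 0 °C → rt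
Reagents that add atoms: none
Why: Dess–Martin oxidation gives the α-methyl aldehyde under neutral conditions that should avoid epimerisation at C4.

Step 8
Reactants: 11 (2S,3R,4Z)-3-[(tert-butyldimethylsilyl)oxy]-2-methyl-7-(trimethylsilyl)hept-4-en-6-ynal
Product: 12 tert-butyldimethyl{[(3Z,5R,6R)-6-methyl-1-(trimethylsilyl)oct-3-ene-1,7-diyn-5-yl]oxy}silane
Conditions: Me3SiCHN2, n-BuLi, THF, −78 °C; then 11, −78 → 0 °C
Reagents that add atoms: (trimethylsilyl)diazomethane, C[Si](C)(C)C=[N+]=[N-]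
Why: Colvin homologation (addition of lithiated trimethylsilyldiazomethane, Peterson-type elimination, 1,2-hydride shift of the alkylidene carbene) turns the aldehyde into the terminal alkyne without the methanolic base that would strip the alkynyl silyl group.

Step 9
Reactants: 12 tert-butyldimethyl{[(3Z,5R,6R)-6-methyl-1-(trimethylsilyl)oct-3-ene-1,7-diyn-5-yl]oxy}silane
Product: 14 tert-butyl{[(3Z,5R,6R,7E)-8-iodo-6,7-dimethyl-1-(trimethylsilyl)octa-3,7-dien-1-yn-5-yl]oxy}dimethylsilane, via alkenylalane 13 (not isolated)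
Conditions: AlMe3 (3 equiv), Cp2ZrCl2 (0.25 equiv), CH2Cl2, 0 °C → rt; then I2, THF, −30 °C
Reagents that add atoms: trimethylaluminium, C[Al](C)C; iodine, II
Why: Negishi zirconium-catalysed carboalumination adds CH3 and Al syn across the terminal alkyne with the methyl on C5 and iodinolysis retains geometry, so the C5=C6 alkene is formed with the tether trans to C7 (E) while the silyl-capped alkyne is inert.

Step 10
Reactants: 14 tert-butyl{[(3Z,5R,6R,7E)-8-iodo-6,7-dimethyl-1-(trimethylsilyl)octa-3,7-dien-1-yn-5-yl]oxy}dimethylsilane; 15 2-[(E)-2-ethoxyethenyl]-4,4,5,5-tetramethyl-1,3,2-dioxaborolane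
Product: 17 tert-butyl{[(3Z,5R,6R,7E,9E)-10-ethoxy-6,7-dimethyldeca-3,7,9-trien-1-yn-5-yl]oxy}dimethylsilane, via silyl-capped dienyne 16 (not isolated)
Conditions: Pd(OAc)2 (5 mol%), SPhos (10 mol%), K3PO4, THF–H2O, 45 °C; then K2CO3, MeOH, rt
Reagents that add atoms: none
Why: Suzuki–Miyaura coupling joins C6 to C7 with retention at both alkenes to give the (E,E)-1-ethoxydiene, and potassium carbonate in methanol then cleaves only the alkynyl C–Si bond (protodesilylation) in the same pot.

Step 11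
Reactants: 17 tert-butyl{[(3Z,5R,6R,7E,9E)-10-ethoxy-6,7-dimethyldeca-3,7,9-trien-1-yn-5-yl]oxy}dimethylsilane
Product: 18 tert-butyl{[(1R,2R,6R,8aR)-6-ethoxy-1,8a-dimethyl-1,2,6,8a-tetrahydronaphthalen-2-yl]oxy}dimethylsilane
Conditions: [RhCl(C8H14)2]2 (2.5 mol%), P[OCH(CF3)2]3 (10 mol%), THF (0.02 M), 25 → 55 °C
Reagents that add atoms: none
Why: Monovalent rhodium binds the terminal alkyne and the s-cis diene of 17, oxidative coupling joins C10 to C5 to give a rhodacycle, and its C6–C7–C8 allyl arm then reductively eliminates onto C9, so C5–C10 and C8–C9 are made in one catalytic event. The closest known reaction type is the rhodium- or nickel-catalysed intramolecular [4+2] cycloaddition of unactivated 1,3-dien-8-ynes, a metal-templated Diels–Alder reaction in which the metal holds the diene s-cis, so the inward methyl on C5 that would retard a thermal cycloaddition of this unactivated alkyne should be tolerated. Ring A closes through the C5–C10 bond in a six-membered exo-dig/exo-trig mode with C1–C4 as tether (the cis C1=C2 alkene holds C10 near C5), and ring B closes through the C8–C9 bond as the six-membered [4+2] ring fused along C5–C10. The new quaternary centre C5 is controlled by C4 with support from C3: in the half-chair of the forming ring A the C4 methyl and the C3 silyloxy group are both pseudo-equatorial and C4–H eclipses C5=C6 (allylic 1,3-strain minimised), so the alkyne should add to the diene face anti to the C4 methyl and the angular methyl should end cis to it. The C8 ethoxy centre (trans to the angular methyl, from suprafacial addition to the E,E-diene) is immaterial because step 12 erases it. The step needs facial selectivity at C5 and [4+2] periselectivity over alkyne oligomerisation; the syn C3/C4 pattern (hence C3 carried as its epimer), the E geometry of C5=C6 with the tether outside, and intramolecularity at high dilution should secure them.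

Step 12
Reactants: 18 tert-butyl{[(1R,2R,6R,8aR)-6-ethoxy-1,8a-dimethyl-1,2,6,8a-tetrahydronaphthalen-2-yl]oxy}dimethylsilane
Product: 19 (4aR,5R,6R)-6-[(tert-butyldimethylsilyl)oxy]-4a,5-dimethyl-5,6-dihydronaphthalen-2(4aH)-one
Conditions: DDQ (1.2 equiv), CH2Cl2–pH 7 buffer (NaH2PO4/Na2HPO4), 0 °C
Reagents that add atoms: water, O
Why: DDQ abstracts hydride from the doubly allylic, ethoxy-bearing C8–H to give a stabilised oxocarbenium ion that water traps at C8 with loss of ethanol (oxidation of an allylic ether to the ketone), which places the carbonyl at C8 without ambiguity.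

Step 13
Reactants: 19 (4aR,5R,6R)-6-[(tert-butyldimethylsilyl)oxy]-4a,5-dimethyl-5,6-dihydronaphthalen-2(4aH)-one
Product: 21 (3S,4aR,5R,6R)-6-[(tert-butyldimethylsilyl)oxy]-3-(2-hydroxypropan-2-yl)-4a,5-dimethyl-4,4a,5,6-tetrahydronaphthalen-2(3H)-one, via lithium dienolate 20 (not isolated)
Conditions: LiBH(s-Bu)3 (1.05 equiv), THF, −78 °C; then acetone, −78 °C; AcOH quench
Reagents that add atoms: acetone, CC(C)=O; LiBH(s-Bu)3, [Li+].CCC(C)[BH-](C(C)CC)C(C)CC (lithium is carried only by intermediate 20)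
Why: Reductive aldol reaction: the bulky hydride should add 1,4 to the less substituted enone terminus C6 (C10 is fully substituted), and the regiodefined enolate 20 then adds to acetone at C7 anti to the angular methyl, a centre that step 14 erases.

Step 14
Reactants: 21 (3S,4aR,5R,6R)-6-[(tert-butyldimethylsilyl)oxy]-3-(2-hydroxypropan-2-yl)-4a,5-dimethyl-4,4a,5,6-tetrahydronaphthalen-2(3H)-one
Product: 23 (4aR,5R,6R)-6-[(tert-butyldimethylsilyl)oxy]-4a,5-dimethyl-3-(propan-2-ylidene)-4,4a,5,6-tetrahydronaphthalen-2(3H)-one, via tertiary mesylate 22 (not isolated)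
Conditions: MsCl, Et3N, CH2Cl2, 0 °C; then DBU, rt
Reagents that add atoms: methanesulfonyl chloride, CS(=O)(=O)Cl (its atoms are carried only by intermediate 22)
Why: Mesylation of the tertiary alcohol followed by base-induced E1cB elimination through the C7 enolate should give only the conjugated, tetrasubstituted isopropylidene ketone.

Step 15
Reactants: 23 (4aR,5R,6R)-6-[(tert-butyldimethylsilyl)oxy]-4a,5-dimethyl-3-(propan-2-ylidene)-4,4a,5,6-tetrahydronaphthalen-2(3H)-one
Product: 24 (4aR,5R,6R)-6-hydroxy-4a,5-dimethyl-3-(propan-2-ylidene)-4,4a,5,6-tetrahydronaphthalen-2(3H)-one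
Conditions: n-Bu4NF, AcOH, THF, 0 °C → rt
Reagents that add atoms: none
Why: Fluoride-mediated desilylation buffered with acetic acid frees the C3 alcohol without base-induced changes to the dienone.

Step 16
Reactants: 25 (2S)-2-methylbutan-1-ol; 26 triethyl (2E)-4-phosphonobut-2-enoate
Product: 29 ethyl (2E,4E,6S)-6-methylocta-2,4-dienoate, via (S)-2-methylbutanal 27 (not isolated), via lithiated phosphonate 28 (not isolated)
Conditions: 25, TEMPO (cat.), PhI(OAc)2, CH2Cl2, 0 °C → rt; washed and dried solution added to 26/LiN(SiMe3)2, THF, −78 → 0 °C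
Reagents that add atoms: LiN(SiMe3)2, [Li+].C[Si](C)(C)[N-][Si](C)(C)C (lithium is carried only by intermediate 28)
Why: TEMPO/PhI(OAc)2 oxidation gives the configurationally labile aldehyde 27 without racemisation, and the vinylogous Horner–Wadsworth–Emmons reaction with anion 28 builds the (2E,4E)-dienoate, the C6 stereocentre coming unchanged from the chiral pool.

Step 17
Reactants: 29 ethyl (2E,4E,6S)-6-methylocta-2,4-dienoate
Product: 30 (2E,4E,6S)-6-methylocta-2,4-dienoic acid
Conditions: LiOH, THF–MeOH–H2O, rt; 1 M HCl work-up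
Reagents that add atoms: lithium hydroxide, [Li+].[OH-] (supplies the carboxyl OH oxygen)
Why: Saponification (ester hydrolysis) under mild conditions gives the acid without touching the remote C6 stereocentre or the diene geometry.

Step 18
Reactants: 24 (4aR,5R,6R)-6-hydroxy-4a,5-dimethyl-3-(propan-2-ylidene)-4,4a,5,6-tetrahydronaphthalen-2(3H)-one; 30 (2E,4E,6S)-6-methylocta-2,4-dienoic acid
Product: 31 (1R,2S,8aR)-1,8a-dimethyl-6-oxo-7-(propan-2-ylidene)-1,2,6,7,8,8a-hexahydronaphthalen-2-yl (2E,4E,6S)-6-methylocta-2,4-dienoate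
Conditions: PPh3, DIAD, toluene, 0 °C → rt
Reagents that add atoms: none
Why: Mitsunobu esterification activates the allylic C3 alcohol as an oxyphosphonium ion that the carboxylate displaces by SN2 with inversion, which should convert the 3-epi alcohol into the natural (3S) ester and set the last stereocentre.

**Compound list**

1 | ethyl (2Z)-3-iodoprop-2-enoate | CCOC(=O)/C=C\I | starting material
2 | ethynyltrimethylsilane | C#C[Si](C)(C)C | starting material
3 | ethyl (2Z)-5-(trimethylsilyl)pent-2-en-4-ynoate | CCOC(=O)/C=C\C#C[Si](C)(C)C | intermediate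
4 | (2Z)-5-(trimethylsilyl)pent-2-en-4-yn-1-ol | OC/C=C\C#C[Si](C)(C)C | intermediate
5 | (2Z)-5-(trimethylsilyl)pent-2-en-4-ynal | O=C/C=C\C#C[Si](C)(C)C | intermediate
6 | (4S)-4-benzyl-3-propanoyl-1,3-oxazolidin-2-one | CCC(=O)N1[C@@H](Cc2ccccc2)COC1=O | starting material
7 | di-n-butylboron (Z)-enolate of 6 | C/C=C(\OB(CCCC)CCCC)N1[C@@H](Cc2ccccc2)COC1=O | intermediate (not isolated)
8 | (4S)-4-benzyl-3-[(2S,3R,4Z)-3-hydroxy-2-methyl-7-(trimethylsilyl)hept-4-en-6-ynoyl]-1,3-oxazolidin-2-one | C[Si](C)(C)C#C/C=C\[C@@H](O)[C@H](C)C(=O)N1[C@@H](Cc2ccccc2)COC1=O | intermediate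
9 | (4S)-4-benzyl-3-[(2S,3R,4Z)-3-[(tert-butyldimethylsilyl)oxy]-2-methyl-7-(trimethylsilyl)hept-4-en-6-ynoyl]-1,3-oxazolidin-2-one | C[Si](C)(C)C#C/C=C\[C@@H](O[Si](C)(C)C(C)(C)C)[C@H](C)C(=O)N1[C@@H](Cc2ccccc2)COC1=O | intermediate
10 | (2R,3R,4Z)-3-[(tert-butyldimethylsilyl)oxy]-2-methyl-7-(trimethylsilyl)hept-4-en-6-yn-1-ol | C[Si](C)(C)C#C/C=C\[C@@H](O[Si](C)(C)C(C)(C)C)[C@H](C)CO | intermediate
11 | (2S,3R,4Z)-3-[(tert-butyldimethylsilyl)oxy]-2-methyl-7-(trimethylsilyl)hept-4-en-6-ynal | C[Si](C)(C)C#C/C=C\[C@@H](O[Si](C)(C)C(C)(C)C)[C@H](C)C=O | intermediate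
12 | tert-butyldimethyl{[(3Z,5R,6R)-6-methyl-1-(trimethylsilyl)oct-3-ene-1,7-diyn-5-yl]oxy}silane | C[Si](C)(C)C#C/C=C\[C@@H](O[Si](C)(C)C(C)(C)C)[C@H](C)C#C | intermediate
13 | [(3Z,5R,6R,7E)-5-[(tert-butyldimethylsilyl)oxy]-6,7-dimethyl-1-(trimethylsilyl)octa-3,7-dien-1-yn-8-yl]dimethylalumane | C[Si](C)(C)C#C/C=C\[C@@H](O[Si](C)(C)C(C)(C)C)[C@H](C)/C(C)=C/[Al](C)C | intermediate (not isolated)
14 | tert-butyl{[(3Z,5R,6R,7E)-8-iodo-6,7-dimethyl-1-(trimethylsilyl)octa-3,7-dien-1-yn-5-yl]oxy}dimethylsilane | C[Si](C)(C)C#C/C=C\[C@@H](O[Si](C)(C)C(C)(C)C)[C@H](C)/C(C)=C/I | intermediate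
15 | 2-[(E)-2-ethoxyethenyl]-4,4,5,5-tetramethyl-1,3,2-dioxaborolane | CCO/C=C/B1OC(C)(C)C(C)(C)O1 | starting material
16 | tert-butyl{[(3Z,5R,6R,7E,9E)-10-ethoxy-6,7-dimethyl-1-(trimethylsilyl)deca-3,7,9-trien-1-yn-5-yl]oxy}dimethylsilane | C[Si](C)(C)C#C/C=C\[C@@H](O[Si](C)(C)C(C)(C)C)[C@H](C)/C(C)=C/C=C/OCC | intermediate (not isolated)
17 | tert-butyl{[(3Z,5R,6R,7E,9E)-10-ethoxy-6,7-dimethyldeca-3,7,9-trien-1-yn-5-yl]oxy}dimethylsilane | C#C/C=C\[C@@H](O[Si](C)(C)C(C)(C)C)[C@H](C)/C(C)=C/C=C/OCC | intermediate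
18 | tert-butyl{[(1R,2R,6R,8aR)-6-ethoxy-1,8a-dimethyl-1,2,6,8a-tetrahydronaphthalen-2-yl]oxy}dimethylsilane | CC(C)(C)[Si](C)(C)O[C@@H]1C=CC2=C[C@H](OCC)C=C[C@]2(C)[C@H]1C | intermediate
19 | (4aR,5R,6R)-6-[(tert-butyldimethylsilyl)oxy]-4a,5-dimethyl-5,6-dihydronaphthalen-2(4aH)-one | CC(C)(C)[Si](C)(C)O[C@@H]1C=CC2=CC(=O)C=C[C@]2(C)[C@H]1C | intermediate
20 | lithium (4aR,5R,6R)-6-[(tert-butyldimethylsilyl)oxy]-4a,5-dimethyl-4,4a,5,6-tetrahydronaphthalen-2-olate | CC(C)(C)[Si](C)(C)O[C@@H]1C=CC2=CC([O-])=CC[C@]2(C)[C@H]1C.[Li+] | intermediate (not isolated)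
21 | (3S,4aR,5R,6R)-6-[(tert-butyldimethylsilyl)oxy]-3-(2-hydroxypropan-2-yl)-4a,5-dimethyl-4,4a,5,6-tetrahydronaphthalen-2(3H)-one | CC(C)(C)[Si](C)(C)O[C@@H]1C=CC2=CC(=O)[C@H](C(C)(C)O)C[C@]2(C)[C@H]1C | intermediate
22 | 2-[(3S,4aR,5R,6R)-6-[(tert-butyldimethylsilyl)oxy]-4a,5-dimethyl-2-oxo-2,3,4,4a,5,6-hexahydronaphthalen-3-yl]propan-2-yl methanesulfonate | CC(C)(C)[Si](C)(C)O[C@@H]1C=CC2=CC(=O)[C@H](C(C)(C)OS(C)(=O)=O)C[C@]2(C)[C@H]1C | intermediate (not isolated)
23 | (4aR,5R,6R)-6-[(tert-butyldimethylsilyl)oxy]-4a,5-dimethyl-3-(propan-2-ylidene)-4,4a,5,6-tetrahydronaphthalen-2(3H)-one | CC(C)(C)[Si](C)(C)O[C@@H]1C=CC2=CC(=O)C(=C(C)C)C[C@]2(C)[C@H]1C | intermediate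
24 | (4aR,5R,6R)-6-hydroxy-4a,5-dimethyl-3-(propan-2-ylidene)-4,4a,5,6-tetrahydronaphthalen-2(3H)-one | O[C@@H]1C=CC2=CC(=O)C(=C(C)C)C[C@]2(C)[C@H]1C | intermediate
25 | (2S)-2-methylbutan-1-ol | CC[C@H](C)CO | starting material
26 | triethyl (2E)-4-phosphonobut-2-enoate | CCOC(=O)/C=C/CP(=O)(OCC)OCC | starting material
27 | (2S)-2-methylbutanal | CC[C@H](C)C=O | intermediate (not isolated)
28 | lithium salt of triethyl (2E)-4-phosphonobut-2-enoate (C4 carbanion) | CCOC(=O)/C=C/[CH-]P(=O)(OCC)OCC.[Li+] | intermediate (not isolated)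
29 | ethyl (2E,4E,6S)-6-methylocta-2,4-dienoate | CC[C@H](C)/C=C/C=C/C(=O)OCC | intermediate
30 | (2E,4E,6S)-6-methylocta-2,4-dienoic acid | CC[C@H](C)/C=C/C=C/C(=O)O | intermediate
31 | (1R,2S,8aR)-1,8a-dimethyl-6-oxo-7-(propan-2-ylidene)-1,2,6,7,8,8a-hexahydronaphthalen-2-yl (2E,4E,6S)-6-methylocta-2,4-dienoate | CC[C@H](C)/C=C/C=C/C(=O)O[C@H]1C=CC2=CC(=O)C(=C(C)C)C[C@]2(C)[C@H]1C | target

**Step count and risks**

Total step count: 18. Longest linear sequence: 16 steps (steps 1–15 and 18); the side-chain acid is made in steps 16–17.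

Steps most likely to fail:

1. Step 11 (cycloaddition). Oxidative coupling at the crowded, methyl-bearing diene terminus may be slow, the enol ether may be lost or may deactivate the catalyst, and facial selectivity at C5 may be insufficient. Fallback: the oxygen at C8 is left out of the cycloaddition substrate and introduced afterwards. Setting out from iodide 14, Stille coupling with tributyl(vinyl)stannane (Pd(PPh3)4, CuI, DMF) should give tert-butyldimethyl{[(3Z,5R,6R,7E)-6,7-dimethyl-1-(trimethylsilyl)deca-3,7,9-trien-1-yn-5-yl]oxy}silane F1. Removal of the alkynyl silyl group (K2CO3, MeOH) should give tert-butyl{[(3Z,5R,6R,7E)-6,7-dimethyldeca-3,7,9-trien-1-yn-5-yl]oxy}dimethylsilane F2. This hydrocarbon dienyne is cyclised with Ni(cod)2 and tris(2-biphenylyl) phosphite (zerovalent nickel, THF, rt), a system suited to hydrocarbon dienynes that form an angular methyl, to give tert-butyl{[(1R,2R,8aR)-1,8a-dimethyl-1,2,6,8a-tetrahydronaphthalen-2-yl]oxy}dimethylsilane F3. The doubly allylic C8 methylene is then oxidised with (C5H5NH)2Cr2O7 and t-BuOOH in benzene, which returns to the route at trienone 19.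

2. Step 13 (reductive aldol). Hydride delivery may lose regiocontrol (1,2- or 1,6-addition), and the acetone adduct may revert by retro-aldol. Fallback: the two events are separated. Setting out from 19, hydrogenation of the disubstituted C6=C7 bond with H2 and RhCl(PPh3)3 in benzene should give (4aR,5R,6R)-6-[(tert-butyldimethylsilyl)oxy]-4a,5-dimethyl-4,4a,5,6-tetrahydronaphthalen-2(3H)-one F4. Kinetic deprotonation at C7 (LDA, THF, −78 °C), transmetalation with ZnCl2 and addition of acetone then give aldol 21, where the route is rejoined.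

3. Step 18 (Mitsunobu). SN2 displacement at C3 may be slow because the carboxylate must approach syn to the axial angular methyl; an acyloxyphosphonium pathway could then give the ester with retention. Fallback: the configuration is corrected by oxidation and reduction, and the ester is made with retention. Setting out from 24, Dess–Martin oxidation should give (1R,8aR)-1,8a-dimethyl-7-(propan-2-ylidene)-8,8a-dihydronaphthalene-2,6(1H,7H)-dione F5. Reduction with NaBH4 and CeCl3·7H2O in MeOH at −78 °C (Luche) should deliver hydride to the less hindered C3 carbonyl on the face anti to the axial angular methyl, giving (4aR,5R,6S)-6-hydroxy-4a,5-dimethyl-3-(propan-2-ylidene)-4,4a,5,6-tetrahydronaphthalen-2(3H)-one F6. Yamaguchi esterification with acid 30 (2,4,6-trichlorobenzoyl chloride, Et3N, then DMAP, toluene) then gives target 31.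

**Further compounds**

F1 | step 11 | tert-butyldimethyl{[(3Z,5R,6R,7E)-6,7-dimethyl-1-(trimethylsilyl)deca-3,7,9-trien-1-yn-5-yl]oxy}silane | C[Si](C)(C)C#C/C=C\[C@@H](O[Si](C)(C)C(C)(C)C)[C@H](C)/C(C)=C/C=C
F2 | step 11 | tert-butyl{[(3Z,5R,6R,7E)-6,7-dimethyldeca-3,7,9-trien-1-yn-5-yl]oxy}dimethylsilane | C#C/C=C\[C@@H](O[Si](C)(C)C(C)(C)C)[C@H](C)/C(C)=C/C=C
F3 | step 11 | tert-butyl{[(1R,2R,8aR)-1,8a-dimethyl-1,2,6,8a-tetrahydronaphthalen-2-yl]oxy}dimethylsilane | CC(C)(C)[Si](C)(C)O[C@@H]1C=CC2=CCC=C[C@]2(C)[C@H]1C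
F4 | step 13 | (4aR,5R,6R)-6-[(tert-butyldimethylsilyl)oxy]-4a,5-dimethyl-4,4a,5,6-tetrahydronaphthalen-2(3H)-one | CC(C)(C)[Si](C)(C)O[C@@H]1C=CC2=CC(=O)CC[C@]2(C)[C@H]1C
F5 | step 18 | (1R,8aR)-1,8a-dimethyl-7-(propan-2-ylidene)-8,8a-dihydronaphthalene-2,6(1H,7H)-dione | O=C1C=CC2=CC(=O)C(=C(C)C)C[C@]2(C)[C@H]1C
F6 | step 18 | (4aR,5R,6S)-6-hydroxy-4a,5-dimethyl-3-(propan-2-ylidene)-4,4a,5,6-tetrahydronaphthalen-2(3H)-one | O[C@H]1C=CC2=CC(=O)C(=C(C)C)C[C@]2(C)[C@H]1C
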